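All runs come from a simulation with constants of no real substance.

The north-east run was my one guide to this flask, so I read from it how fast [free monomer] fell on a logarithmic scale and how fast that fall itself slowed.

- north-east: free monomer 0.050 M; transfer agent 0.015 M; initiator 5 mol%; run made earlier
- flask: free monomer 0.050 M; transfer agent 0.0150 M; initiator 2.5 mol%; time 2.5 min

- north-east (time / s: monomer in chains / %, free monomer / %): 10.0: 20.3, 79.3; 12.0: 24.2, 75.3; 20.0: 36.0, 64.1; 30.0: 47.4, 52.5; 50.0: 61.5, 38.5

(standard deviation of a reading: 0.3 percentage points)

- what was read earlier has a scatter of 0.3 percentage points, one standard deviation
- no earlier run changes the charge of initiator; that part of a forecast is a guess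

* how much monomer in chains the flask holds at 2.5 min, in percent of the free monomer charged
* how much free monomer the flask holds at 2.5 min, in percent of the free monomer charged

In the north-east run the slope of −ln[free monomer] read 0.0206 /s between 10.0 s and 30.0 s, and it was lower between 30.0 s and 50.0 s, at 0.0155 /s, so it faded at about 0.0142 /s. I froze that fade for the flask, whose [transfer agent] matches the north-east run, and ran the slope back to a start of 0.0274 /s. A slope fading steadily adds up to a finite exponent, the starting slope over the fade, which came to 1.92 for the north-east run. With the initiator at half that charge I halved the starting slope, which gave the flask a reach, the exponent its fading slope adds up to, of 0.962. By 2.5 min I reckoned 88.2% of it used, an exponent of 0.849, so I reckoned 42.8% free and 57.2% in chains.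

The weak link was that halving, since no earlier run changed the initiator. A square root would suit a supply still being fed, but in the north-east run the slope over the first 10.0 s, 0.0232 /s, already stood above the later 0.0206 /s. That looked to me like a stock made at the outset that then merely faded, and a stock goes with its charge, so I kept the first power.

The forecast put 72% in chains and 28% free, “with wide ranges”, which differs from my reckoning. The flask gave 57.8% in chains and 41.9% free.

    free monomer + initiator → living end + monomer in chains (k = 8.60 /M/s)
    free monomer + living end → monomer in chains + living end, rate k2*[living end]*[free monomer] (k = 10.0 /M/s)
    living end + transfer agent → dead chain (kL = 0.740 /M/s)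
    living end + monomer in chains → dead end (k = 0.110 /M/s)

The reach of 0.962 leaves 38.2% free, and the flask left until 25.0 min holds 36.6%. For the neighbouring flask, with 0.025 M of transfer agent, I kept the flask's starting slope and raised the fade by the transfer constant 0.74 /M/s times the extra transfer agent, to 0.0216 /s. Its reach then came to 0.633, and by 2.5 min that reckons to 54.4% free. That neighbouring flask holds 53.2% free monomer.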